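**Retrosynthetic overview**

1. Target ⇐ one hydrogenation that saturates a C4=C5 (Z)-alkene and removes two phenol benzyl ethers; the acetate is put on the free C2 alcohol just before.
2. C8 ketone ⇐ Weinreb amide + n-pentylmagnesium bromide; C4=C5 ⇐ Wittig olefination of a β-silyloxy aldehyde with the ylide of (3-carboxypropyl)triphenylphosphonium bromide.
3. Aldehyde ⇐ (S)-β-hydroxy ester, whose single stereocentre comes from ketoreductase (NADPH-dependent enzyme) reduction of an achiral 4-aryl-3-oxobutanoate.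
4. β-Keto ester ⇐ Masamune–Brooks homologation of 3,5-bis(benzyloxy)phenylacetic acid, made from methyl 3,5-dihydroxyphenylacetate.
5. No ring is formed: the benzene ring is bought intact and the rest is an open chain.

Assumption: the SMILES is read as the (2R)-acetate (C2 of the tridecane chain), and a ketoreductase screening panel containing (S)-selective, isopropanol-tolerant enzymes is taken as purchasable.

**Route**

Step 1
Reactants: 1 methyl 2-(3,5-dihydroxyphenyl)acetate; 2 benzyl bromide
Product: 3 methyl 2-[3,5-bis(benzyloxy)phenyl]acetate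
Conditions: BnBr (2.3 equiv), K2CO3 (3 equiv), DMF, rt, 16 h
Reagents that add atoms: benzyl bromide, BrCc1ccccc1
Why: Williamson ether synthesis: carbonate deprotonates only the two phenols, which are O-benzylated by the reactive benzylic bromide while the methyl ester is untouched.

Step 2
Reactants: 3 methyl 2-[3,5-bis(benzyloxy)phenyl]acetate; 4 lithium hydroxide
Product: 5 2-[3,5-bis(benzyloxy)phenyl]acetic acid
Conditions: LiOH·H2O (3 equiv), THF/MeOH/H2O 3:1:1, rt; then 1 M HCl to pH 2
Reagents that add atoms: lithium hydroxide, [Li+].[OH-]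
Why: Saponification of an unhindered methyl ester by hydroxide, to which the benzyl aryl ethers are inert.

Step 3
Reactants: 5 2-[3,5-bis(benzyloxy)phenyl]acetic acid; 6 1,1'-carbonyldiimidazole; 7 potassium ethyl malonate
Product: 10 ethyl 4-[3,5-bis(benzyloxy)phenyl]-3-oxobutanoate, via acyl imidazolide 8 (not isolated), via acylmalonate magnesium enolate 9 (not isolated)
Conditions: CDI (1.2 equiv), THF, rt, 2 h; then KO2CCH2CO2Et (2 equiv)/MgCl2 (2 equiv)/Et3N (3 equiv) premixed in MeCN, rt to 45 °C, 16 h; 1 M HCl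
Reagents that add atoms: potassium ethyl malonate, [K+].[O-]C(=O)CC(=O)OCC
Why: Masamune–Brooks homologation: the acyl imidazolide C-acylates the magnesium enolate of the malonate half-ester and the adduct loses CO2, giving the β-keto ester under nearly neutral conditions that avoid self-condensation of the arylacetyl unit.

Step 4
Reactants: 10 ethyl 4-[3,5-bis(benzyloxy)phenyl]-3-oxobutanoate
Product: 11 ethyl (3S)-4-[3,5-bis(benzyloxy)phenyl]-3-hydroxybutanoate
Conditions: (S)-selective ketoreductase (KRED), NADP+ (0.5 mol%), i-PrOH (20% v/v, hydride donor and cosolvent), DMSO (5% v/v), 0.1 M KH2PO4/K2HPO4 buffer pH 7.0, 30 °C, 24 h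
Reagents that add atoms: none
Why: Enzymatic asymmetric carbonyl reduction by a ketoreductase (NADPH-dependent oxidoreductase of the alcohol dehydrogenase class, cofactor recycled by the same enzyme oxidising isopropanol): β-keto esters are the best-behaved substrate class, and the active site delivers hydride from NADPH only to the re face of the C3 ketone, creating the sole stereocentre as (S).

Step 5
Reactants: 11 ethyl (3S)-4-[3,5-bis(benzyloxy)phenyl]-3-hydroxybutanoate; 12 tert-butyldimethylsilyl chloride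
Product: 13 ethyl (3S)-4-[3,5-bis(benzyloxy)phenyl]-3-[(tert-butyldimethylsilyl)oxy]butanoate
Conditions: TBSCl (1.5 equiv), imidazole (3 equiv), DMF, rt, 12 h
Reagents that add atoms: tert-butyldimethylsilyl chloride, CC(C)(C)[Si](C)(C)Cl
Why: Imidazole-promoted O-silylation (Corey protocol) masks the secondary alcohol for the hydride, ylide and Grignard steps, and only the O–H bond reacts, so the stereocentre is untouched.

Step 6
Reactants: 13 ethyl (3S)-4-[3,5-bis(benzyloxy)phenyl]-3-[(tert-butyldimethylsilyl)oxy]butanoate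
Product: 14 (3S)-4-[3,5-bis(benzyloxy)phenyl]-3-[(tert-butyldimethylsilyl)oxy]butan-1-ol
Conditions: i-Bu2AlH (2.5 equiv), CH2Cl2, −78 to 0 °C; aq. KNaC4H4O6 work-up
Reagents that add atoms: none
Why: Exhaustive aluminium hydride reduction of the ester to the primary alcohol, chosen over a partial reduction because complete reduction cannot over- or under-shoot; silyl and benzyl ethers are inert.

Step 7
Reactants: 14 (3S)-4-[3,5-bis(benzyloxy)phenyl]-3-[(tert-butyldimethylsilyl)oxy]butan-1-ol
Product: 15 (3S)-4-[3,5-bis(benzyloxy)phenyl]-3-[(tert-butyldimethylsilyl)oxy]butanal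
Conditions: Dess–Martin periodinane (1.3 equiv), CH2Cl2, 0 °C to rt, 1 h; aq. NaHCO3/Na2S2O3 work-up
Reagents that add atoms: none
Why: Dess–Martin oxidation stops at the aldehyde under nearly neutral conditions, so the β-silyloxy group is not eliminated and the adjacent stereocentre is not disturbed.

Step 8
Reactants: 15 (3S)-4-[3,5-bis(benzyloxy)phenyl]-3-[(tert-butyldimethylsilyl)oxy]butanal; 16 (3-carboxypropyl)triphenylphosphonium bromide
Product: 18 (4Z,7R)-8-[3,5-bis(benzyloxy)phenyl]-7-[(tert-butyldimethylsilyl)oxy]oct-4-enoic acid, via carboxylate ylide 17 (not isolated)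
Conditions: 16 (2 equiv), NaN(SiMe3)2 (3.9 equiv), THF, 0 °C, 30 min; then 15, −78 °C to rt; cold 0.5 M HCl to pH 3
Reagents that add atoms: (3-carboxypropyl)triphenylphosphonium bromide, [Br-].OC(=O)CCC[P+](c1ccccc1)(c1ccccc1)c1ccccc1
Why: Wittig olefination with a non-stabilised ylide under lithium-free conditions is kinetically Z-selective and adds C5 to C8 with the carboxyl already at the future ketone carbon; the alkene geometry is of no consequence because the double bond is later hydrogenated.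

Step 9
Reactants: 18 (4Z,7R)-8-[3,5-bis(benzyloxy)phenyl]-7-[(tert-butyldimethylsilyl)oxy]oct-4-enoic acid; 6 1,1'-carbonyldiimidazole; 19 N,O-dimethylhydroxylamine hydrochloride
Product: 21 (4Z,7R)-8-[3,5-bis(benzyloxy)phenyl]-7-[(tert-butyldimethylsilyl)oxy]-N-methoxy-N-methyloct-4-enamide, via acyl imidazolide 20 (not isolated)
Conditions: CDI (1.2 equiv), CH2Cl2, rt, 1 h; then MeNH(OMe)·HCl (1.5 equiv), rt, 12 h
Reagents that add atoms: N,O-dimethylhydroxylamine hydrochloride, Cl.CNOC
Why: Weinreb amide formation by CDI activation and aminolysis runs at neutral pH, so the silyl ether, the alkene and the remote stereocentre are unaffected.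

Step 10
Reactants: 21 (4Z,7R)-8-[3,5-bis(benzyloxy)phenyl]-7-[(tert-butyldimethylsilyl)oxy]-N-methoxy-N-methyloct-4-enamide; 22 n-pentylmagnesium bromide
Product: 24 (9Z,12R)-13-[3,5-bis(benzyloxy)phenyl]-12-[(tert-butyldimethylsilyl)oxy]tridec-9-en-6-one, via magnesium hemiaminal chelate 23 (not isolated)
Conditions: n-C5H11MgBr (2 equiv), THF, 0 °C, 2 h; cold 0.5 M HCl
Reagents that add atoms: n-pentylmagnesium bromide, CCCCC[Mg]Br
Why: Weinreb ketone synthesis: the Grignard adduct is held as a five-membered magnesium chelate that collapses to the ketone only on work-up, so exactly one pentyl group is added.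

Step 11
Reactants: 24 (9Z,12R)-13-[3,5-bis(benzyloxy)phenyl]-12-[(tert-butyldimethylsilyl)oxy]tridec-9-en-6-one
Product: 25 (9Z,12R)-13-[3,5-bis(benzyloxy)phenyl]-12-hydroxytridec-9-en-6-one
Conditions: HF·pyridine, pyridine, THF, 0 °C to rt, 12 h
Reagents that add atoms: none
Why: Fluoride-driven desilylation cleaves only the Si–O bond (driven by the strong Si–F bond), leaving benzyl ethers, ketone and alkene alone and retaining configuration because the C–O bond is never broken.

Step 12
Reactants: 25 (9Z,12R)-13-[3,5-bis(benzyloxy)phenyl]-12-hydroxytridec-9-en-6-one; 26 acetic anhydride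
Product: 27 (2R,4Z)-1-[3,5-bis(benzyloxy)phenyl]-8-oxotridec-4-en-2-yl acetate
Conditions: Ac2O (2 equiv), pyridine (4 equiv), DMAP (0.1 equiv), CH2Cl2, rt, 4 h
Reagents that add atoms: acetic anhydride, CC(=O)OC(C)=O
Why: DMAP-catalysed O-acylation of the only free hydroxyl group, with retention at the stereocentre since the reaction takes place at oxygen.

Step 13
Reactants: 27 (2R,4Z)-1-[3,5-bis(benzyloxy)phenyl]-8-oxotridec-4-en-2-yl acetate
Product: 28 (2R)-1-(3,5-dihydroxyphenyl)-8-oxotridecan-2-yl acetate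
Conditions: H2 (1 atm), 10% Pd/C, EtOAc, rt, 6 h
Reagents that add atoms: none
Why: Heterogeneous catalytic hydrogenation saturates the alkene and hydrogenolyses both benzyl aryl ethers in one operation, while the dialkyl ketone and the non-benzylic acetate are inert at 1 atm in a non-alcoholic solvent.

**Compound list**

1 | methyl 2-(3,5-dihydroxyphenyl)acetate | COC(=O)Cc1cc(O)cc(O)c1 | starting material
2 | benzyl bromide | BrCc1ccccc1 | starting material
3 | methyl 2-[3,5-bis(benzyloxy)phenyl]acetate | COC(=O)Cc1cc(OCc2ccccc2)cc(OCc2ccccc2)c1 | intermediate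
4 | lithium hydroxide (used as the monohydrate) | [Li+].[OH-] | starting material
5 | 2-[3,5-bis(benzyloxy)phenyl]acetic acid | OC(=O)Cc1cc(OCc2ccccc2)cc(OCc2ccccc2)c1 | intermediate
6 | 1,1'-carbonyldiimidazole (CDI) | O=C(n1ccnc1)n1ccnc1 | starting material
7 | potassium ethyl malonate (potassium 3-ethoxy-3-oxopropanoate) | [K+].[O-]C(=O)CC(=O)OCC | starting material
8 | 2-[3,5-bis(benzyloxy)phenyl]-1-(1H-imidazol-1-yl)ethan-1-one (acyl imidazolide) | O=C(Cc1cc(OCc2ccccc2)cc(OCc2ccccc2)c1)n1ccnc1 | intermediate (not isolated)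
9 | (2Z)-4-[3,5-bis(benzyloxy)phenyl]-2-(ethoxycarbonyl)-3-hydroxybut-2-enoic acid, present in the flask as its magnesium chelate and drawn as the neutral ester-chelated enol | CCOC(=O)/C(C(O)=O)=C(\O)Cc1cc(OCc2ccccc2)cc(OCc2ccccc2)c1 | intermediate (not isolated)
10 | ethyl 4-[3,5-bis(benzyloxy)phenyl]-3-oxobutanoate | CCOC(=O)CC(=O)Cc1cc(OCc2ccccc2)cc(OCc2ccccc2)c1 | intermediate
11 | ethyl (3S)-4-[3,5-bis(benzyloxy)phenyl]-3-hydroxybutanoate | CCOC(=O)C[C@@H](O)Cc1cc(OCc2ccccc2)cc(OCc2ccccc2)c1 | intermediate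
12 | tert-butyldimethylsilyl chloride | CC(C)(C)[Si](C)(C)Cl | starting material
13 | ethyl (3S)-4-[3,5-bis(benzyloxy)phenyl]-3-[(tert-butyldimethylsilyl)oxy]butanoate | CCOC(=O)C[C@@H](O[Si](C)(C)C(C)(C)C)Cc1cc(OCc2ccccc2)cc(OCc2ccccc2)c1 | intermediate
14 | (3S)-4-[3,5-bis(benzyloxy)phenyl]-3-[(tert-butyldimethylsilyl)oxy]butan-1-ol | OCC[C@@H](O[Si](C)(C)C(C)(C)C)Cc1cc(OCc2ccccc2)cc(OCc2ccccc2)c1 | intermediate
15 | (3S)-4-[3,5-bis(benzyloxy)phenyl]-3-[(tert-butyldimethylsilyl)oxy]butanal | O=CC[C@@H](O[Si](C)(C)C(C)(C)C)Cc1cc(OCc2ccccc2)cc(OCc2ccccc2)c1 | intermediate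
16 | (3-carboxypropyl)triphenylphosphonium bromide | [Br-].OC(=O)CCC[P+](c1ccccc1)(c1ccccc1)c1ccccc1 | starting material
17 | sodium 4-(triphenyl-λ5-phosphanylidene)butanoate (carboxylate ylide) | [Na+].[O-]C(=O)CCC=P(c1ccccc1)(c1ccccc1)c1ccccc1 | intermediate (not isolated)
18 | (4Z,7R)-8-[3,5-bis(benzyloxy)phenyl]-7-[(tert-butyldimethylsilyl)oxy]oct-4-enoic acid | OC(=O)CC/C=C\C[C@@H](O[Si](C)(C)C(C)(C)C)Cc1cc(OCc2ccccc2)cc(OCc2ccccc2)c1 | intermediate
19 | N,O-dimethylhydroxylamine hydrochloride | Cl.CNOC | starting material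
20 | (4Z,7R)-8-[3,5-bis(benzyloxy)phenyl]-7-[(tert-butyldimethylsilyl)oxy]-1-(1H-imidazol-1-yl)oct-4-en-1-one (acyl imidazolide) | O=C(CC/C=C\C[C@@H](O[Si](C)(C)C(C)(C)C)Cc1cc(OCc2ccccc2)cc(OCc2ccccc2)c1)n1ccnc1 | intermediate (not isolated)
21 | (4Z,7R)-8-[3,5-bis(benzyloxy)phenyl]-7-[(tert-butyldimethylsilyl)oxy]-N-methoxy-N-methyloct-4-enamide | CON(C)C(=O)CC/C=C\C[C@@H](O[Si](C)(C)C(C)(C)C)Cc1cc(OCc2ccccc2)cc(OCc2ccccc2)c1 | intermediate
22 | n-pentylmagnesium bromide | CCCCC[Mg]Br | starting material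
23 | bromomagnesium (9Z,12R)-13-[3,5-bis(benzyloxy)phenyl]-12-[(tert-butyldimethylsilyl)oxy]-6-[methoxy(methyl)amino]tridec-9-en-6-olate (chelated tetrahedral adduct; both epimers at the transient C6, which is lost on collapse) | CCCCCC(O[Mg]Br)(N(C)OC)CC/C=C\C[C@@H](O[Si](C)(C)C(C)(C)C)Cc1cc(OCc2ccccc2)cc(OCc2ccccc2)c1 | intermediate (not isolated)
24 | (9Z,12R)-13-[3,5-bis(benzyloxy)phenyl]-12-[(tert-butyldimethylsilyl)oxy]tridec-9-en-6-one | CCCCCC(=O)CC/C=C\C[C@@H](O[Si](C)(C)C(C)(C)C)Cc1cc(OCc2ccccc2)cc(OCc2ccccc2)c1 | intermediate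
25 | (9Z,12R)-13-[3,5-bis(benzyloxy)phenyl]-12-hydroxytridec-9-en-6-one | CCCCCC(=O)CC/C=C\C[C@@H](O)Cc1cc(OCc2ccccc2)cc(OCc2ccccc2)c1 | intermediate
26 | acetic anhydride | CC(=O)OC(C)=O | starting material
27 | (2R,4Z)-1-[3,5-bis(benzyloxy)phenyl]-8-oxotridec-4-en-2-yl acetate | CCCCCC(=O)CC/C=C\C[C@@H](OC(C)=O)Cc1cc(OCc2ccccc2)cc(OCc2ccccc2)c1 | intermediate
28 | (2R)-1-(3,5-dihydroxyphenyl)-8-oxotridecan-2-yl acetate | CCCCCC(=O)CCCCC[C@H](Cc1cc(O)cc(O)c1)OC(C)=O | target

**Step count and risk**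

Total step count: 13. Longest linear sequence: 13 steps (1 to 28); the route is fully linear.

The three steps most likely to fail:

Step 4 (enzymatic reduction). The risk is that no panel enzyme turns over the bulky, water-insoluble bis(benzyl ether) 10 with useful rate or selectivity. The fallback sets out from 10 and comes back at 11. The benzyl ethers are first removed (H2, 10% Pd/C, EtOAc, rt) to give the water-soluble ethyl 4-(3,5-dihydroxyphenyl)-3-oxobutanoate F1, which is the size of the 4-aryl-3-oxobutanoates that ketoreductases accept routinely. The same ketoreductase/NADP+/i-PrOH system then reduces it to ethyl (3S)-4-(3,5-dihydroxyphenyl)-3-hydroxybutanoate F2. Phenol-selective Williamson re-benzylation (BnBr, K2CO3, acetone, reflux; the secondary alcohol is not deprotonated by carbonate) returns 11.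

Step 8 (Wittig olefination). The risks are β-elimination of the silyloxy group from aldehyde 15 under the basic ylide and a low yield with the poorly soluble carboxylate ylide. The fallback sets out from 14 and comes back at 18; it exchanges the roles of the two olefination partners so that neither 15 nor the carboxylate ylide is needed. Appel-type iodination of 14 (I2, PPh3, imidazole, CH2Cl2, 0 °C) gives tert-butyl{[(2S)-1-[3,5-bis(benzyloxy)phenyl]-4-iodobutan-2-yl]oxy}dimethylsilane F3. Heating with PPh3 in MeCN at 80 °C gives [(3S)-4-[3,5-bis(benzyloxy)phenyl]-3-[(tert-butyldimethylsilyl)oxy]butyl]triphenylphosphonium iodide F4. NaN(SiMe3)2 in THF at −78 °C gives the ylide tert-butyl{[(2S)-1-[3,5-bis(benzyloxy)phenyl]-4-(triphenyl-λ5-phosphanylidene)butan-2-yl]oxy}dimethylsilane F5, used in solution. It reacts Z-selectively with commercial methyl 4-oxobutanoate (COC(=O)CCC=O) to give methyl (4Z,7R)-8-[3,5-bis(benzyloxy)phenyl]-7-[(tert-butyldimethylsilyl)oxy]oct-4-enoate F6. LiOH in THF/H2O at rt then gives 18.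

Step 13 (global hydrogenation). The risks are incomplete debenzylation, partial reduction of the ketone, or loss of material at the last step through oxidation of the free resorcinol on the catalyst. The fallback sets out from 27 and comes back at 28; it separates alkene saturation from deprotection and uses no hydrogenation catalyst. Diimide generated from KO2CN=NCO2K and AcOH (MeOH/pyridine, rt) saturates the alkene to give (2R)-1-[3,5-bis(benzyloxy)phenyl]-8-oxotridecan-2-yl acetate F7 without touching ketone, acetate or benzyl ethers. BCl3 with pentamethylbenzene as cation scavenger (CH2Cl2, −78 °C) then cleaves the two aryl benzyl ethers to give 28; the acetate and the ketone survive these conditions.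

**Further compounds**

F1 | step 4 | ethyl 4-(3,5-dihydroxyphenyl)-3-oxobutanoate | CCOC(=O)CC(=O)Cc1cc(O)cc(O)c1
F2 | step 4 | ethyl (3S)-4-(3,5-dihydroxyphenyl)-3-hydroxybutanoate | CCOC(=O)C[C@@H](O)Cc1cc(O)cc(O)c1
F3 | step 8 | tert-butyl{[(2S)-1-[3,5-bis(benzyloxy)phenyl]-4-iodobutan-2-yl]oxy}dimethylsilane | ICC[C@@H](O[Si](C)(C)C(C)(C)C)Cc1cc(OCc2ccccc2)cc(OCc2ccccc2)c1
F4 | step 8 | [(3S)-4-[3,5-bis(benzyloxy)phenyl]-3-[(tert-butyldimethylsilyl)oxy]butyl]triphenylphosphonium iodide | [I-].C(C[C@@H](O[Si](C)(C)C(C)(C)C)Cc1cc(OCc2ccccc2)cc(OCc2ccccc2)c1)[P+](c1ccccc1)(c1ccccc1)c1ccccc1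
F5 | step 8 | tert-butyl{[(2S)-1-[3,5-bis(benzyloxy)phenyl]-4-(triphenyl-λ5-phosphanylidene)butan-2-yl]oxy}dimethylsilane | C(C[C@@H](O[Si](C)(C)C(C)(C)C)Cc1cc(OCc2ccccc2)cc(OCc2ccccc2)c1)=P(c1ccccc1)(c1ccccc1)c1ccccc1
F6 | step 8 | methyl (4Z,7R)-8-[3,5-bis(benzyloxy)phenyl]-7-[(tert-butyldimethylsilyl)oxy]oct-4-enoate | COC(=O)CC/C=C\C[C@@H](O[Si](C)(C)C(C)(C)C)Cc1cc(OCc2ccccc2)cc(OCc2ccccc2)c1
F7 | step 13 | (2R)-1-[3,5-bis(benzyloxy)phenyl]-8-oxotridecan-2-yl acetate | CCCCCC(=O)CCCCC[C@@H](OC(C)=O)Cc1cc(OCc2ccccc2)cc(OCc2ccccc2)c1
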